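**Retrosynthetic overview**
1. The quinone methide comes from acid-triggered global deprotection and dehydration of a bis(4-MOMO-phenyl)carbinol, made by double addition of 4-(MOMO)phenyllithium to a hindered methyl benzoate.
2. The CH2OH comes from the less hindered of two esters (selective saponification, mixed-anhydride reduction); the diaryl alkyne comes from Sonogashira coupling of an aryl triflate.
3. Key disconnection: the central benzene ring, the only ring built and built first, comes from intermolecular Michael addition of dimethyl 3-oxopentanedioate to a 3-arylpropynal, then intramolecular aldol condensation and aromatisation to a 2-hydroxyisophthalate.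
4. The ynal and the aryl alkyne come from 2,4-dihydroxybenzaldehyde and 4-hydroxybenzaldehyde (MOM protection, Ohira–Bestmann, formylation); the aryllithium comes from 4-bromophenol. The quinoid ring is unveiled last from one of the two 4-oxyphenyl rings.

Assumption: the target has no stereocentre and no stereogenic double bond (the two arms of the quinoid ring are identical), so the compound drawn is achiral and is made as such.

**Route**

Step 1
Reactants: 1 2,4-dihydroxybenzaldehyde
Product: 2 2,4-bis(methoxymethoxy)benzaldehyde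
Conditions: MOMCl (3 equiv), i-Pr2NEt (4 equiv), CH2Cl2, 0 °C → reflux
Reagents that add atoms: chloromethyl methyl ether COCCl
Why: O-alkylation (MOM protection) of both phenols by the reactive α-chloro ether gives acetals that are stable to base, organolithiums and Pd but cleaved by acid at the end.

Step 2
Reactants: 2 2,4-bis(methoxymethoxy)benzaldehyde
Product: 3 1-ethynyl-2,4-bis(methoxymethoxy)benzene
Conditions: Ohira–Bestmann reagent (1.3 equiv), K2CO3 (2 equiv), MeOH, rt
Reagents that add atoms: dimethyl (1-diazo-2-oxopropyl)phosphonate COP(=O)(OC)C(=[N+]=[N-])C(C)=O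
Why: Seyferth–Gilbert homologation (Ohira–Bestmann variant) turns the non-enolisable aldehyde into the terminal alkyne under mild base that leaves MOM ethers intact.

Step 3
Reactants: 3 1-ethynyl-2,4-bis(methoxymethoxy)benzene
Product: 6 3-[2,4-bis(methoxymethoxy)phenyl]prop-2-ynal, via lithium acetylide 4 (not isolated), via lithium hemiaminolate 5 (not isolated)
Conditions: n-BuLi (1.05 equiv), THF, −78 °C; DMF (2 equiv), −78 → 0 °C; reverse quench into 10% aq KH2PO4/MTBE, 0 °C
Reagents that add atoms: N,N-dimethylformamide CN(C)C=O; n-butyllithium [Li]CCCC (its lithium stays only in intermediates 4 and 5)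
Why: Acetylide formylation works because the alkyne C–H is deprotonated far faster than any ortho-lithiation, and the DMF adduct survives until the buffered reverse quench releases the ynal.

Step 4 (key step)
Reactants: 6 3-[2,4-bis(methoxymethoxy)phenyl]prop-2-ynal; 7 dimethyl 3-oxopentanedioate
Product: 10 dimethyl 4-[2,4-bis(methoxymethoxy)phenyl]-2-hydroxybenzene-1,3-dicarboxylate, via Michael adduct 8 (not isolated), via cyclic aldol 9 (not isolated)
Conditions: 7 (1.1 equiv), NaH (1.1 equiv), THF, 0 °C; add 6, 0 °C → rt; 1 M aq HCl to pH 3, 0 °C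
Reagents that add atoms: none
Why: Intermolecular Michael addition of the doubly stabilised enolate to the ynal β-carbon joins the two fragments; the second active methylene then closes on the aldehyde by intramolecular aldol (Knoevenagel) condensation and the dienone tautomerises to the phenol, aromatisation being the driving force.

Step 5
Reactants: 10 dimethyl 4-[2,4-bis(methoxymethoxy)phenyl]-2-hydroxybenzene-1,3-dicarboxylate
Product: 11 dimethyl 4-[2,4-bis(methoxymethoxy)phenyl]-2-{[(trifluoromethyl)sulfonyl]oxy}benzene-1,3-dicarboxylate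
Conditions: Tf2O (1.3 equiv), pyridine (3 equiv), CH2Cl2, −10 → 0 °C
Reagents that add atoms: trifluoromethanesulfonic anhydride O=S(=O)(OS(=O)(=O)C(F)(F)F)C(F)(F)F
Why: O-sulfonylation of the acidic salicylate-type phenol gives an electron-poor aryl triflate ready for Pd coupling, and excess pyridine protects the MOM acetals.

Step 6
Reactants: 12 4-hydroxybenzaldehyde
Product: 13 4-(methoxymethoxy)benzaldehyde
Conditions: MOMCl (1.3 equiv), i-Pr2NEt (1.6 equiv), CH2Cl2, 0 °C → rt
Reagents that add atoms: chloromethyl methyl ether COCCl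
Why: Routine MOM protection (O-alkylation) of an unhindered phenol.

Step 7
Reactants: 13 4-(methoxymethoxy)benzaldehyde
Product: 14 1-ethynyl-4-(methoxymethoxy)benzene
Conditions: Ohira–Bestmann reagent (1.3 equiv), K2CO3 (2 equiv), MeOH, rt
Reagents that add atoms: dimethyl (1-diazo-2-oxopropyl)phosphonate COP(=O)(OC)C(=[N+]=[N-])C(C)=O
Why: Seyferth–Gilbert homologation (Ohira–Bestmann variant) of an aryl aldehyde to the terminal alkyne.

Step 8
Reactants: 11 dimethyl 4-[2,4-bis(methoxymethoxy)phenyl]-2-{[(trifluoromethyl)sulfonyl]oxy}benzene-1,3-dicarboxylate; 14 1-ethynyl-4-(methoxymethoxy)benzene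
Product: 15 dimethyl 4-[2,4-bis(methoxymethoxy)phenyl]-2-{[4-(methoxymethoxy)phenyl]ethynyl}benzene-1,3-dicarboxylate
Conditions: 14 (1.3 equiv), PdCl2(PPh3)2 (5 mol %), CuI (10 mol %), Et3N (4 equiv), DMF, 65 °C, degassed
Reagents that add atoms: none
Why: In this Sonogashira coupling the two ortho esters make the triflate electron-poor so oxidative addition is fast, and the slim copper acetylide tolerates the flanking groups.

Step 9
Reactants: 15 dimethyl 4-[2,4-bis(methoxymethoxy)phenyl]-2-{[4-(methoxymethoxy)phenyl]ethynyl}benzene-1,3-dicarboxylate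
Product: 16 4-[2,4-bis(methoxymethoxy)phenyl]-3-(methoxycarbonyl)-2-{[4-(methoxymethoxy)phenyl]ethynyl}benzoic acid
Conditions: LiOH·H2O (1.5 equiv), THF/MeOH/H2O 3:1:1, 0 °C → rt; 1 M aq HCl to pH 3, 0 °C
Reagents that add atoms: lithium hydroxide [Li+].[OH-]
Why: Saponification (BAc2) is selective for the ester with one ortho substituent, because the ester wedged between the alkyne and the twisted biaryl ring is a di-ortho-substituted benzoate and resists hydroxide attack.

Step 10
Reactants: 16 4-[2,4-bis(methoxymethoxy)phenyl]-3-(methoxycarbonyl)-2-{[4-(methoxymethoxy)phenyl]ethynyl}benzoic acid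
Product: 18 methyl 6-[2,4-bis(methoxymethoxy)phenyl]-3-(hydroxymethyl)-2-{[4-(methoxymethoxy)phenyl]ethynyl}benzoate, via mixed anhydride 17 (not isolated)
Conditions: i-BuOCOCl (1.2 equiv), N-methylmorpholine (1.3 equiv), THF, −15 °C; then NaBH4 (3 equiv), H2O, −15 → 0 °C
Reagents that add atoms: isobutyl chloroformate CC(C)COC(=O)Cl (its atoms stay only in intermediate 17)
Why: Mixed carbonic anhydride activation followed by borohydride reduction converts the acid to the alcohol without touching the hindered methyl ester or the alkyne (no borane, so no hydroboration).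

Step 11
Reactants: 18 methyl 6-[2,4-bis(methoxymethoxy)phenyl]-3-(hydroxymethyl)-2-{[4-(methoxymethoxy)phenyl]ethynyl}benzoate
Product: 19 methyl 6-[2,4-bis(methoxymethoxy)phenyl]-3-{[(tert-butyldimethylsilyl)oxy]methyl}-2-{[4-(methoxymethoxy)phenyl]ethynyl}benzoate
Conditions: TBSCl (1.3 equiv), imidazole (2.5 equiv), DMF, rt
Reagents that add atoms: tert-butyldimethylsilyl chloride CC(C)(C)[Si](C)(C)Cl
Why: Silylation masks the primary benzylic alcohol so that no alkoxide next to the alkyne is present in the organolithium step.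

Step 12
Reactants: 20 4-bromophenol
Product: 21 1-bromo-4-(methoxymethoxy)benzene
Conditions: MOMCl (1.3 equiv), i-Pr2NEt (1.6 equiv), CH2Cl2, 0 °C → rt
Reagents that add atoms: chloromethyl methyl ether COCCl
Why: Routine MOM protection (O-alkylation) of the phenol before halogen–metal exchange.

Step 13
Reactants: 19 methyl 6-[2,4-bis(methoxymethoxy)phenyl]-3-{[(tert-butyldimethylsilyl)oxy]methyl}-2-{[4-(methoxymethoxy)phenyl]ethynyl}benzoate; 21 1-bromo-4-(methoxymethoxy)benzene
Product: 24 {6-[2,4-bis(methoxymethoxy)phenyl]-3-{[(tert-butyldimethylsilyl)oxy]methyl}-2-{[4-(methoxymethoxy)phenyl]ethynyl}phenyl}bis[4-(methoxymethoxy)phenyl]methanol, via aryllithium 22 (not isolated), via diaryl ketone 23 (not isolated)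
Conditions: 21 (3.5 equiv), n-BuLi (3.4 equiv), THF, −78 °C; add 19, −78 → 0 °C (rt if needed); then H2O
Reagents that add atoms: n-butyllithium [Li]CCCC (its lithium stays only in intermediate 22)
Why: Bromine–lithium exchange followed by double nucleophilic acyl addition (ester to ketone to tertiary carbinol) installs both identical aryl groups at once; the linear alkyne leaves one face of the carbonyl open to the unhindered para-substituted aryllithium.

Step 14
Reactants: 24 {6-[2,4-bis(methoxymethoxy)phenyl]-3-{[(tert-butyldimethylsilyl)oxy]methyl}-2-{[4-(methoxymethoxy)phenyl]ethynyl}phenyl}bis[4-(methoxymethoxy)phenyl]methanol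
Product: 26 Selaginellin F, via deprotected carbinol 25 (not isolated)
Conditions: 3 M aq HCl/MeOH/THF 1:4:2, 45 °C; then aq NaHCO3 to pH 6–7, EtOAc
Reagents that add atoms: none
Why: Acid-catalysed acetal and silyl ether cleavage removes the five MOM groups and the TBS group, and the freed bis(4-hydroxyphenyl)carbinol ionises and loses water to the p-quinone methide (fuchsone formation); no stereocentre is created.

**Compound list**
1 | 2,4-dihydroxybenzaldehyde | O=Cc1ccc(O)cc1O | starting material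
2 | 2,4-bis(methoxymethoxy)benzaldehyde | O=Cc1ccc(OCOC)cc1OCOC | intermediate
3 | 1-ethynyl-2,4-bis(methoxymethoxy)benzene | C#Cc1ccc(OCOC)cc1OCOC | intermediate
4 | lithium {[2,4-bis(methoxymethoxy)phenyl]ethynide} | [Li]C#Cc1ccc(OCOC)cc1OCOC | intermediate (not isolated)
5 | lithium 3-[2,4-bis(methoxymethoxy)phenyl]-1-(dimethylamino)prop-2-yn-1-olate (racemic) | [Li]OC(N(C)C)C#Cc1ccc(OCOC)cc1OCOC | intermediate (not isolated)
6 | 3-[2,4-bis(methoxymethoxy)phenyl]prop-2-ynal | O=CC#Cc1ccc(OCOC)cc1OCOC | intermediate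
7 | dimethyl 3-oxopentanedioate (dimethyl 1,3-acetonedicarboxylate) | COC(=O)CC(=O)CC(=O)OC | starting material
8 | dimethyl 2-{(1E)-1-[2,4-bis(methoxymethoxy)phenyl]-3-oxoprop-1-en-1-yl}-3-oxopentanedioate (the isomer that cyclises; E/Z equilibrate through the dienolate) | COC(=O)CC(=O)C(C(=O)OC)/C(=C\C=O)c1ccc(OCOC)cc1OCOC | intermediate (not isolated)
9 | dimethyl 4-[2,4-bis(methoxymethoxy)phenyl]-6-hydroxy-2-oxocyclohex-4-ene-1,3-dicarboxylate (diastereomer mixture; all stereocentres lost on aromatisation) | COC(=O)C1C(O)C=C(c2ccc(OCOC)cc2OCOC)C(C(=O)OC)C1=O | intermediate (not isolated)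
10 | dimethyl 4-[2,4-bis(methoxymethoxy)phenyl]-2-hydroxybenzene-1,3-dicarboxylate | COC(=O)c1ccc(-c2ccc(OCOC)cc2OCOC)c(C(=O)OC)c1O | intermediate
11 | dimethyl 4-[2,4-bis(methoxymethoxy)phenyl]-2-{[(trifluoromethyl)sulfonyl]oxy}benzene-1,3-dicarboxylate | COC(=O)c1ccc(-c2ccc(OCOC)cc2OCOC)c(C(=O)OC)c1OS(=O)(=O)C(F)(F)F | intermediate
12 | 4-hydroxybenzaldehyde | O=Cc1ccc(O)cc1 | starting material
13 | 4-(methoxymethoxy)benzaldehyde | O=Cc1ccc(OCOC)cc1 | intermediate
14 | 1-ethynyl-4-(methoxymethoxy)benzene | C#Cc1ccc(OCOC)cc1 | intermediate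
15 | dimethyl 4-[2,4-bis(methoxymethoxy)phenyl]-2-{[4-(methoxymethoxy)phenyl]ethynyl}benzene-1,3-dicarboxylate | COC(=O)c1ccc(-c2ccc(OCOC)cc2OCOC)c(C(=O)OC)c1C#Cc1ccc(OCOC)cc1 | intermediate
16 | 4-[2,4-bis(methoxymethoxy)phenyl]-3-(methoxycarbonyl)-2-{[4-(methoxymethoxy)phenyl]ethynyl}benzoic acid | OC(=O)c1ccc(-c2ccc(OCOC)cc2OCOC)c(C(=O)OC)c1C#Cc1ccc(OCOC)cc1 | intermediate
17 | isobutyl carbonic anhydride of acid 16 | CC(C)COC(=O)OC(=O)c1ccc(-c2ccc(OCOC)cc2OCOC)c(C(=O)OC)c1C#Cc1ccc(OCOC)cc1 | intermediate (not isolated)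
18 | methyl 6-[2,4-bis(methoxymethoxy)phenyl]-3-(hydroxymethyl)-2-{[4-(methoxymethoxy)phenyl]ethynyl}benzoate | OCc1ccc(-c2ccc(OCOC)cc2OCOC)c(C(=O)OC)c1C#Cc1ccc(OCOC)cc1 | intermediate
19 | methyl 6-[2,4-bis(methoxymethoxy)phenyl]-3-{[(tert-butyldimethylsilyl)oxy]methyl}-2-{[4-(methoxymethoxy)phenyl]ethynyl}benzoate | CC(C)(C)[Si](C)(C)OCc1ccc(-c2ccc(OCOC)cc2OCOC)c(C(=O)OC)c1C#Cc1ccc(OCOC)cc1 | intermediate
20 | 4-bromophenol | Oc1ccc(Br)cc1 | starting material
21 | 1-bromo-4-(methoxymethoxy)benzene | COCOc1ccc(Br)cc1 | intermediate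
22 | [4-(methoxymethoxy)phenyl]lithium | [Li]c1ccc(OCOC)cc1 | intermediate (not isolated)
23 | {6-[2,4-bis(methoxymethoxy)phenyl]-3-{[(tert-butyldimethylsilyl)oxy]methyl}-2-{[4-(methoxymethoxy)phenyl]ethynyl}phenyl}[4-(methoxymethoxy)phenyl]methanone | CC(C)(C)[Si](C)(C)OCc1ccc(-c2ccc(OCOC)cc2OCOC)c(C(=O)c2ccc(OCOC)cc2)c1C#Cc1ccc(OCOC)cc1 | intermediate (not isolated)
24 | {6-[2,4-bis(methoxymethoxy)phenyl]-3-{[(tert-butyldimethylsilyl)oxy]methyl}-2-{[4-(methoxymethoxy)phenyl]ethynyl}phenyl}bis[4-(methoxymethoxy)phenyl]methanol | CC(C)(C)[Si](C)(C)OCc1ccc(-c2ccc(OCOC)cc2OCOC)c(C(O)(c2ccc(OCOC)cc2)c2ccc(OCOC)cc2)c1C#Cc1ccc(OCOC)cc1 | intermediate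
25 | 2-[hydroxybis(4-hydroxyphenyl)methyl]-4-(hydroxymethyl)-3-[(4-hydroxyphenyl)ethynyl]biphenyl-2',4'-diol | OCc1ccc(-c2ccc(O)cc2O)c(C(O)(c2ccc(O)cc2)c2ccc(O)cc2)c1C#Cc1ccc(O)cc1 | intermediate (not isolated)
26 | Selaginellin F, 4-{[2',4'-dihydroxy-4-(hydroxymethyl)-3-[(4-hydroxyphenyl)ethynyl]biphenyl-2-yl](4-hydroxyphenyl)methylidene}cyclohexa-2,5-dien-1-one (achiral) | O=C1C=CC(=C(c2ccc(O)cc2)c2c(-c3ccc(O)cc3O)ccc(CO)c2C#Cc2ccc(O)cc2)C=C1 | target

**Totals**
Total step count: 14.
Longest linear sequence: 11 steps from 2,4-dihydroxybenzaldehyde (steps 1, 2, 3, 4, 5, 8, 9, 10, 11, 13, 14).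

**Three steps most likely to fail**

Step 13 (double aryllithium addition to the di-ortho-substituted ester). If 19 is recovered or the reaction stalls, the carbinol carbon is built one aryl at a time, setting out from 19. DIBAL-H (CH2Cl2, −78 → 0 °C) reduces the ester to {6-[2,4-bis(methoxymethoxy)phenyl]-3-{[(tert-butyldimethylsilyl)oxy]methyl}-2-{[4-(methoxymethoxy)phenyl]ethynyl}phenyl}methanol F4. Dess–Martin periodinane (NaHCO3, CH2Cl2) then gives 6-[2,4-bis(methoxymethoxy)phenyl]-3-{[(tert-butyldimethylsilyl)oxy]methyl}-2-{[4-(methoxymethoxy)phenyl]ethynyl}benzaldehyde F5. Addition of 22 (from 21 and n-BuLi, THF, −78 °C) to this far more reactive aldehyde gives racemic {6-[2,4-bis(methoxymethoxy)phenyl]-3-{[(tert-butyldimethylsilyl)oxy]methyl}-2-{[4-(methoxymethoxy)phenyl]ethynyl}phenyl}[4-(methoxymethoxy)phenyl]methanol F6. A second Dess–Martin oxidation comes back to the route at ketone 23, now isolated, which takes up a second equivalent of 22 (anhydrous CeCl3 as additive, THF, −78 → 0 °C) to give 24.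

Step 4 (Michael/aldol aromatic annulation with the base-sensitive ynal). If 6 polymerises or O-cyclised products dominate, the fallback sets out from aldehyde 2 and uses the enal oxidation level instead. Wittig olefination with (triphenylphosphoranylidene)acetaldehyde (toluene, 80 °C) gives (E)-3-[2,4-bis(methoxymethoxy)phenyl]prop-2-enal F1. Pyrrolidine/benzoic acid (20 mol %, CH2Cl2, rt) catalyses Michael addition of 7 to F1 and the in-flask Knoevenagel-type aldol condensation, giving dimethyl 6-[2,4-bis(methoxymethoxy)phenyl]-2-oxocyclohex-3-ene-1,3-dicarboxylate F2 (racemic diastereomer and keto–enol mixture). Dehydrogenation with DDQ (1,4-dioxane, rt → 60 °C) aromatises F2 and comes back to the route at phenol 10.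

Step 8 (Sonogashira on the doubly ortho-substituted triflate). If the amine cleaves the triflate back to 10 faster than coupling occurs, the fallback sets out from alkyne 14. It is converted (n-BuLi, THF, −78 °C; then Bu3SnCl) into tributyl{[4-(methoxymethoxy)phenyl]ethynyl}stannane F3. F3 is joined to 11 in a base-free, copper-free Stille coupling (Pd(PPh3)4, LiCl, 1,4-dioxane, 95 °C), which comes back to the route at 15.

**Further compounds**
F1 | step 4 | (E)-3-[2,4-bis(methoxymethoxy)phenyl]prop-2-enal | O=C/C=C/c1ccc(OCOC)cc1OCOC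
F2 | step 4 | dimethyl 6-[2,4-bis(methoxymethoxy)phenyl]-2-oxocyclohex-3-ene-1,3-dicarboxylate (racemic diastereomer mixture; stereocentres lost on aromatisation) | COC(=O)C1=CCC(c2ccc(OCOC)cc2OCOC)C(C(=O)OC)C1=O
F3 | step 8 | tributyl{[4-(methoxymethoxy)phenyl]ethynyl}stannane | CCCC[Sn](CCCC)(CCCC)C#Cc1ccc(OCOC)cc1
F4 | step 13 | {6-[2,4-bis(methoxymethoxy)phenyl]-3-{[(tert-butyldimethylsilyl)oxy]methyl}-2-{[4-(methoxymethoxy)phenyl]ethynyl}phenyl}methanol | CC(C)(C)[Si](C)(C)OCc1ccc(-c2ccc(OCOC)cc2OCOC)c(CO)c1C#Cc1ccc(OCOC)cc1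
F5 | step 13 | 6-[2,4-bis(methoxymethoxy)phenyl]-3-{[(tert-butyldimethylsilyl)oxy]methyl}-2-{[4-(methoxymethoxy)phenyl]ethynyl}benzaldehyde | CC(C)(C)[Si](C)(C)OCc1ccc(-c2ccc(OCOC)cc2OCOC)c(C=O)c1C#Cc1ccc(OCOC)cc1
F6 | step 13 | {6-[2,4-bis(methoxymethoxy)phenyl]-3-{[(tert-butyldimethylsilyl)oxy]methyl}-2-{[4-(methoxymethoxy)phenyl]ethynyl}phenyl}[4-(methoxymethoxy)phenyl]methanol (racemic; stereocentre removed by oxidation) | CC(C)(C)[Si](C)(C)OCc1ccc(-c2ccc(OCOC)cc2OCOC)c(C(O)c2ccc(OCOC)cc2)c1C#Cc1ccc(OCOC)cc1
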